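## The problem

Target 17 is a flavone: a benzopyran-4-one (rings A and C) joined through the single bond C2–C1' to a pentasubstituted benzene (ring B). It has no stereocenter, so the task is purely one of regiochemistry among six oxygen substituents. Ring A needs a free 5-OH next to the C4 carbonyl and a 7-OMe, a pattern that the symmetric ketone 12 already contains. Ring B is the real difficulty: C2' to C5' carry four contiguous oxygens, free hydroxyls at C2' and C5' and methyl ethers at C3' and C4', and no cheap arene offers this array with phenols and ethers already told apart. The sensitive parts are the ring B hydroquinone (oxidized to a quinone by air once base is present), the 2'-OH (it could add to the enone while ring C is built) and the pyranone (opened by hot hydroxide, reducible under forcing hydrogenation). Both ring B phenols must therefore stay masked to the last step and be released under neutral conditions. The enabling feature is that the unit C2'(OH)–C3'(OMe)–C4'(OMe)–C5'(OH) has exactly the oxygen pattern of dimethyl squarate 4 after ring expansion. The two carbonyl carbons of 4 become the two para phenols and its two enol ether carbons the vicinal methyl ethers. C1' and C6' come from a 1,1-disubstituted alkene whose substituent is a masked formyl group for ring C.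

## Retrosynthesis

17 ⇒ 16. The O–H bonds at C5, C2' and C5' are traced back to three benzyl ethers. Benzyl is preferred to methyl, because no methyl ether then has to be cleaved next to two that must stay. It is preferred to silyl or acetal groups because the ethers must pass hydroxide (step 7), dilute acid (step 5) and 130 °C (step 8). The skeleton of 16 is the same, but every phenol is inert. The forward step must cleave one chelated and one hindered benzyl ether without reducing the pyranone, which points to neutral hydrogenolysis.

16 ⇒ 14 (through 15). The O1–C2 bond is cut and two hydrogens are returned to C2–C3, which opens ring C to the 2'-hydroxychalcone 14; in the forward sense the closure passes through flavanone 15. The neighbouring cut, a 1,3-diketone closed by dehydration, would need ring B at the acid oxidation level. The ring expansion below delivers the aldehyde level, so the chalcone is the shorter link. The forward reaction must close the ring by oxa-Michael addition and dehydrogenate it in the presence of benzyl ethers and two electron-rich arenes.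

14 ⇒ 11 + 13. The enone double bond (C2=C3 of the flavone) is cut: C3 comes from the acetyl methyl of ketone 13 and C2 from the formyl carbon of aldehyde 11. This is the convergent cut of the plan, giving two fragments of similar size, each with one aromatic ring. The forward crossed aldol condensation is unambiguous, because only 13 can enolize and only 11 is a reactive electrophile.

13 ⇒ 12. One O–benzyl bond is cut. Ketone 12 is symmetric, so either hydroxyl gives the same monoether and the forward reaction only has to stop after one alkylation.

11 ⇒ 9 (through 10). Both ring B O–benzyl bonds are cut and the formyl group is returned to its diethyl acetal. Benzylation comes before unmasking of the aldehyde, so that the phenols are capped while the acid-labile acetal is still in place. The precursor 9 is the free hydroquinone that the ring expansion delivers, with phenols and methyl ethers already distinguished. The forward step must alkylate an air-sensitive hydroquinone completely, one position being flanked on both sides, and then hydrolyse the acetal with dilute acid.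

9 ⇒ 6 (through 8 and 7). The bond C5'–C6' of ring B is cut and C2' is reconnected to C5', which turns the benzene ring into the cyclobutenone 6 carrying the alkene on its carbinol carbon. The neighbouring cuts, stepwise oxidation and selective dealkylation of a polymethoxyarene, would have to tell four similar oxygens apart. Here the distinction is inherited from the difference between carbonyl and enol ether carbons of the squarate. The precursor has one four-membered ring and no arene. The forward reaction is a four-electron ring opening, a six-electron ring closure and an enolization, all without reagent. It must keep the acetal and the hydroquinone intact at about 110 °C.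

6 ⇒ 4 + 5 (from 3). The bond C1'–C2' between the alkene carbon and the carbinol carbon is cut, giving dimethyl squarate 4 and the vinyllithium 5, an α-formylvinyl anion equivalent generated from bromide 3. Because 4 is symmetric, the choice of carbonyl is immaterial. The forward reaction must stop at a single 1,2-addition.

3 ⇒ 2 ⇒ 1. The C–Br bond of 3 is traced through dibromide 2 to the commercial acetal 1 by dehydrobromination and bromination. Two simple steps turn a bulk chemical into the three-carbon unit that supplies C1', C6' and the future C2.

## Roads not taken

Alternative 1: The cut opens ring A between C4a and C8a and ring C between O1 and C2, leading to the open-chain aroyl tetraketo ester A1. In the forward sense Mg(OMe)2 in methanol would template a Claisen condensation of the C4a methylene onto the ester carbon. Acid would then close the pyranone by attack of a phenol oxygen on the aroyl carbon, giving the 5,7-dihydroxyflavone A2.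
- Merit: two rings form in one operation from an acyclic chain. In bond economy this is better than the three steps (6, 7 and 8) that the chosen plan spends on joining ring A and closing ring C.
- Weak points: a chain with four ketone carbonyls can also fold by aldol reactions to isomeric resorcinol-type rings. Its assembly needs polyanion acylations with a hindered ring B ester. A2 still needs O-methylation at C7 only, which is reliable because the 5-OH is chelated, but it is a further step.
- Above all, the 2,5-bis(benzyloxy)-3,4-dimethoxyphenyl unit with its differentiated oxygens is taken for granted.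
- Comparison: the chosen plan buys ring A ready-made in 12 and places its one demanding step on ring B, the part that cannot be bought.

Alternative 2: The cut is C4–C4a, which leads to the 3-aryloxycinnamic acid A3. Activation of A3 as its mixed anhydride with trifluoroacetic anhydride would let the acyl carbon attack the carbon ortho to the ether oxygen of the symmetric dimethoxyphenoxy ring. This closes ring C and gives the 5,7-dimethoxyflavone A4.
- Merits: both ortho positions of the phenoxy ring are equivalent, so the acylation has one outcome. The endgame is at least as short as steps 7 and 8 of the chosen plan.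
- Weak points: A4 carries a 5-OMe that must later be cleaved in the presence of three other methyl ethers. Two of these sit on ring B between oxygens that can chelate a Lewis acid once the benzyl groups are gone. The strongly acidic acylating medium also invites benzyl transfer on the very electron-rich ring B. Ring B is again presupposed.
- Comparison: the chosen plan carries the C5 oxygen as a benzyl ether, so no methyl ether is ever cleaved. Against the shorter chromone assembly of this alternative it has to set one extra protection step (step 6).

Alternative 3: The cut removes ring A at C5–C6, C7–C8 and C4a–C5, leading to the pyranonyl diazoketone A5 and methoxyethyne A6. Photochemical Wolff rearrangement of A5 would give a ketene that adds A6 to a vinylcyclobutenone. Four-electron opening and six-electron closure onto the pyranone carbon would then give the flavone A7.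
- Merits: the logic is the same ketene electrocyclization as in the chosen key step. It delivers the 5-OH free and the 7-OMe in place, with the regiochemistry fixed by the polarization of the ynol ether. It needs no protecting group on ring A, which in that respect is better than the chosen plan.
- Weak points: 4-pyranones are themselves photoreactive at the wavelengths of the Wolff step. The closing carbon belongs to an electron-poor, cross-conjugated ring. A6 is volatile and unstable and has to be prepared. A5 requires a 6-arylpyranone carboxylic acid and a diazoketone synthesis. Ring B is left unsolved.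
- Comparison: ring A is the part that is commercially available. The chosen plan therefore spends the electrocyclization on ring B and accepts a benzyl group on ring A as the price.

Key step: step 4

Assumption: compounds 1, 4 and 12 are purchased. Hydroquinone 9 is not purified but concentrated under argon and carried on at once. The racemic centers of 2, 6 and 15 are all destroyed later, so no stereochemistry needs control.

## Route

Step 1
Reactants: 1 acrolein diethyl acetal (3,3-diethoxyprop-1-ene)
Product: 2 2,3-dibromo-1,1-diethoxypropane (racemic)
Conditions: Br2 (1.0 equiv), CH2Cl2, −20 °C to 0 °C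
Reagents that add atoms: bromine, BrBr
Why: Electrophilic anti addition of bromine to the terminal alkene through a bromonium ion; the acetal is inert in the cold without water or acid, and the racemic center at C2 disappears in step 2.

Step 2
Reactants: 2 2,3-dibromo-1,1-diethoxypropane (racemic)
Product: 3 2-bromo-3,3-diethoxyprop-1-ene
Conditions: KOtBu (1.05 equiv), THF, 0 °C
Reagents that add atoms: none
Why: E2 dehydrobromination: the C2 hydrogen, acidified by the geminal bromine and the adjacent acetal carbon, is lost together with the primary bromide to give the 1,1-disubstituted vinyl bromide; one equivalent of base at 0 °C should stop before the second elimination to the alkyne.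

Step 3
Reactants: 3 2-bromo-3,3-diethoxyprop-1-ene; 4 dimethyl squarate (3,4-dimethoxycyclobut-3-ene-1,2-dione)
Product: 6 4-(3,3-diethoxyprop-1-en-2-yl)-4-hydroxy-2,3-dimethoxycyclobut-2-en-1-one (racemic), via vinyllithium 5 (not isolated)
Conditions: t-BuLi (2.0 equiv), THF, −78 °C; cannulated into 4 (1.1 equiv), THF, −78 °C; aq. NH4Cl, −78 °C
Reagents that add atoms: none
Why: Bromine–lithium exchange at −78 °C (the second equivalent of t-BuLi destroys the tert-butyl bromide formed) gives 5, stabilized by chelation to the acetal oxygens, which undergoes the 1,2-addition of organolithium reagents to squarate esters at one of the two equivalent carbonyls of 4. Inverse addition keeps 4 in excess and should suppress a second addition; the new carbinol center is racemic and is removed in step 4.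

Step 4
Reactants: 6 4-(3,3-diethoxyprop-1-en-2-yl)-4-hydroxy-2,3-dimethoxycyclobut-2-en-1-one (racemic)
Product: 9 2-(diethoxymethyl)-5,6-dimethoxybenzene-1,4-diol, via dienylketene 7 (not isolated), via cyclohexadienone 8 (not isolated)
Conditions: toluene (degassed), 110 °C, argon
Reagents that add atoms: none
Why: The closest known reaction type is the Moore rearrangement, the thermal ring expansion of squarate-derived 4-alkenyl-4-hydroxycyclobutenones to hydroquinones, and 6 belongs to this substrate class. Heating cleaves the C1–C4 bond of the cyclobutenone in a conrotatory four-electron electrocyclic opening to give dienylketene 7. The step needs torquoselectivity, since only an alkenyl group cis to the ketene can cyclize; the donor hydroxyl on C4 secures it by rotating outward, which turns the alkenyl group inward. Ring B is then closed by a thermal disrotatory six-electron electrocyclization in which the ketene carbon bonds to the terminal methylene (bond C5'–C6'), giving cyclohexadienone 8. Enolization of 8, driven by aromatization, should deliver 9 with the former carbonyl carbons as the free phenols at C5' and C2' and the enol ether carbons as the methyl ethers at C4' and C3', so the regiochemistry is fixed by connectivity. No stereocenter is formed and the racemic carbinol center of 6 is destroyed. The medium is neutral and free of oxygen so that the diethyl acetal and the hydroquinone survive.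

Step 5
Reactants: 9 2-(diethoxymethyl)-5,6-dimethoxybenzene-1,4-diol
Product: 11 2,5-bis(benzyloxy)-3,4-dimethoxybenzaldehyde, via dibenzyl ether acetal 10 (not isolated)
Conditions: BnBr (2.5 equiv), K2CO3, DMF, argon, 50 °C; extractive work-up; then 1 M HCl, THF, rt
Reagents that add atoms: benzyl bromide, BrCc1ccccc1; water, O
Why: Williamson ether synthesis on both phenoxides under argon, so that the hydroquinone dianion is alkylated and not oxidized; the base-stable diethyl acetal of the crude 10 is then hydrolysed by dilute acid, which is fast for an electron-rich benzaldehyde acetal and leaves benzyl and methyl ethers untouched.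

Step 6
Reactants: 12 2',6'-dihydroxy-4'-methoxyacetophenone
Product: 13 1-[2-(benzyloxy)-6-hydroxy-4-methoxyphenyl]ethan-1-one
Conditions: BnBr (1.05 equiv), K2CO3, acetone, reflux
Reagents that add atoms: benzyl bromide, BrCc1ccccc1
Why: Williamson etherification; the two hydroxyls of 12 are equivalent by symmetry, and after the first alkylation the remaining hydroxyl is held in a hydrogen bond to the acetyl carbonyl, so one equivalent of benzyl bromide with a weak base should stop at the monoether.

Step 7
Reactants: 11 2,5-bis(benzyloxy)-3,4-dimethoxybenzaldehyde; 13 1-[2-(benzyloxy)-6-hydroxy-4-methoxyphenyl]ethan-1-one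
Product: 14 (2E)-1-[2-(benzyloxy)-6-hydroxy-4-methoxyphenyl]-3-[2,5-bis(benzyloxy)-3,4-dimethoxyphenyl]prop-2-en-1-one
Conditions: KOH, EtOH/THF, rt
Reagents that add atoms: none
Why: Claisen–Schmidt condensation: the enolate of methyl ketone 13 adds to the non-enolizable aldehyde 11 and the aldol loses water by an E1cB path to the conjugated enone, the E alkene being the thermodynamic product. Benzyl and methyl ethers are inert to ethanolic KOH, and any partial closure to flavanone 15 is harmless because step 8 converts it as well.

Step 8
Reactants: 14 (2E)-1-[2-(benzyloxy)-6-hydroxy-4-methoxyphenyl]-3-[2,5-bis(benzyloxy)-3,4-dimethoxyphenyl]prop-2-en-1-one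
Product: 16 5-(benzyloxy)-2-[2,5-bis(benzyloxy)-3,4-dimethoxyphenyl]-7-methoxy-4H-chromen-4-one, via flavanone 15 (not isolated)
Conditions: I2 (0.1 equiv), DMSO, 130 °C
Reagents that add atoms: none
Why: Iodine–DMSO oxidative cyclization of a 2'-hydroxychalcone: intramolecular oxa-Michael addition (6-endo-trig) gives flavanone 15, α-iodination and loss of HI give the chromone, and DMSO reoxidizes HI so that iodine is needed only in catalytic amount. The racemic C2 center of 15 is removed by the dehydrogenation.

Step 9
Reactants: 16 5-(benzyloxy)-2-[2,5-bis(benzyloxy)-3,4-dimethoxyphenyl]-7-methoxy-4H-chromen-4-one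
Product: 17 2-(2,5-dihydroxy-3,4-dimethoxyphenyl)-5-hydroxy-7-methoxy-4H-chromen-4-one (CNP0170944.0)
Conditions: H2 (1 atm), Pd/C (10%), EtOAc/MeOH, rt
Reagents that add atoms: none
Why: Catalytic hydrogenolysis of the three aryl benzyl ethers; aryl methyl ethers and the conjugated pyranone should be inert under these mild conditions, and the neutral medium avoids base-promoted air oxidation of the liberated ring B hydroquinone.

## Compound list

1 | acrolein diethyl acetal (3,3-diethoxyprop-1-ene) | C=CC(OCC)OCC | starting material
2 | 2,3-dibromo-1,1-diethoxypropane (racemic) | CCOC(OCC)C(Br)CBr | intermediate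
3 | 2-bromo-3,3-diethoxyprop-1-ene | CCOC(OCC)C(Br)=C | intermediate
4 | dimethyl squarate (3,4-dimethoxycyclobut-3-ene-1,2-dione) | COC1=C(OC)C(=O)C1=O | starting material
5 | (3,3-diethoxyprop-1-en-2-yl)lithium | [Li]C(=C)C(OCC)OCC | intermediate (not isolated)
6 | 4-(3,3-diethoxyprop-1-en-2-yl)-4-hydroxy-2,3-dimethoxycyclobut-2-en-1-one (racemic) | CCOC(OCC)C(=C)C1(O)C(OC)=C(OC)C1=O | intermediate
7 | (3Z)-5-(diethoxymethyl)-4-hydroxy-2,3-dimethoxyhexa-1,3,5-trien-1-one | O=C=C(OC)/C(OC)=C(/O)C(=C)C(OCC)OCC | intermediate (not isolated)
8 | 5-(diethoxymethyl)-4-hydroxy-2,3-dimethoxycyclohexa-2,4-dien-1-one | CCOC(OCC)C1=C(O)C(OC)=C(OC)C(=O)C1 | intermediate (not isolated)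
9 | 2-(diethoxymethyl)-5,6-dimethoxybenzene-1,4-diol | CCOC(OCC)c1cc(O)c(OC)c(OC)c1O | intermediate
10 | 1,4-bis(benzyloxy)-5-(diethoxymethyl)-2,3-dimethoxybenzene | CCOC(OCC)c1cc(OCc2ccccc2)c(OC)c(OC)c1OCc3ccccc3 | intermediate (not isolated)
11 | 2,5-bis(benzyloxy)-3,4-dimethoxybenzaldehyde | O=Cc1cc(OCc2ccccc2)c(OC)c(OC)c1OCc3ccccc3 | intermediate
12 | 2',6'-dihydroxy-4'-methoxyacetophenone | COc1cc(O)c(C(C)=O)c(O)c1 | starting material
13 | 1-[2-(benzyloxy)-6-hydroxy-4-methoxyphenyl]ethan-1-one | COc1cc(O)c(C(C)=O)c(OCc2ccccc2)c1 | intermediate
14 | (2E)-1-[2-(benzyloxy)-6-hydroxy-4-methoxyphenyl]-3-[2,5-bis(benzyloxy)-3,4-dimethoxyphenyl]prop-2-en-1-one | COc1cc(O)c(C(=O)/C=C/c2cc(OCc3ccccc3)c(OC)c(OC)c2OCc4ccccc4)c(OCc5ccccc5)c1 | intermediate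
15 | 5-(benzyloxy)-2-[2,5-bis(benzyloxy)-3,4-dimethoxyphenyl]-7-methoxy-2,3-dihydro-4H-chromen-4-one (racemic) | COc1cc(OCc2ccccc2)c3C(=O)CC(c4cc(OCc5ccccc5)c(OC)c(OC)c4OCc6ccccc6)Oc3c1 | intermediate (not isolated)
16 | 5-(benzyloxy)-2-[2,5-bis(benzyloxy)-3,4-dimethoxyphenyl]-7-methoxy-4H-chromen-4-one | COc1cc(OCc2ccccc2)c3c(=O)cc(-c4cc(OCc5ccccc5)c(OC)c(OC)c4OCc6ccccc6)oc3c1 | intermediate
17 | 2-(2,5-dihydroxy-3,4-dimethoxyphenyl)-5-hydroxy-7-methoxy-4H-chromen-4-one (CNP0170944.0) | COc1cc(O)c2c(=O)cc(-c3cc(O)c(OC)c(OC)c3O)oc2c1 | target

## Step count and least certain steps

Total: 9 steps. Longest linear sequence: 8 steps (1, 2, 3, 4, 5, 7, 8, 9) from acetal 1; step 6 is the one-step side branch from 12.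

Step 4 (key step).
- Most likely failure: ionization of the diethyl acetal assisted by the neighbouring C2' phenol at 110 °C, with loss of ethanol and oligomerization through a quinone-methide-type species.
- Next most likely: air oxidation of the electron-rich hydroquinone during concentration. Either would erode 9 before it can be protected in step 5.
- Fallback: setting out from 6, the tertiary alcohol would be silylated (Et3SiOTf, 2,6-lutidine, CH2Cl2, −78 °C) to 4-(3,3-diethoxyprop-1-en-2-yl)-2,3-dimethoxy-4-[(triethylsilyl)oxy]cyclobut-2-en-1-one F1.
- Thermolysis of F1 under the conditions of step 4 follows the same electrocyclic sequence, since a silyloxy donor also rotates outward. It should give 5-(diethoxymethyl)-2,3-dimethoxy-4-[(triethylsilyl)oxy]phenol F2, in which the oxygen next to the acetal stays capped and no free hydroquinone exists.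
- Treatment of F2 with BnBr, K2CO3 and CsF in DMF would benzylate the free phenol, remove the silyl group with fluoride and benzylate the phenoxide released. This leads to 10, where the route is rejoined at the acid hydrolysis of step 5.

Step 3.
- Most likely failures: incomplete bromine–lithium exchange or protonation of 5 before it meets 4, a second addition of 5 to the product, and acid-induced loss of methanol from 6 on silica gel.
- Fallback: setting out from 4, commercially available 3,3-diethoxyprop-1-yne would be deprotonated (n-BuLi, THF, −78 °C) to (3,3-diethoxyprop-1-yn-1-yl)lithium F3, a nucleophile that is formed more easily and is more robust.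
- Addition of F3 to 4 would give racemic 4-(3,3-diethoxyprop-1-yn-1-yl)-4-hydroxy-2,3-dimethoxycyclobut-2-en-1-one F4.
- Heating F4 (p-xylene, 138 °C) would trigger the alkynyl variant of the same squarate ring expansion (enynylketene, ring closure to a diradical, hydrogen transfer). It would give 2-(diethoxymethyl)-5,6-dimethoxycyclohexa-2,5-diene-1,4-dione F5.
- Reduction of F5 with aqueous Na2S2O4 (EtOAc/H2O, rt, argon) returns to the route at 9.
- This path is held in reserve because the diradical can also close to a five-membered ring and because it arrives at the quinone oxidation level. The alkenyl substrate 6 gives the hydroquinone directly by a closed-shell six-electron closure.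

Step 8.
- Most likely failures: cleavage of the chelated 5-O-benzyl ether by the HI formed, electrophilic iodination of the electron-rich ring A at C6 or C8, and stalling at flavanone 15.
- Fallback: setting out from 11 and 13, the ring is built through a 1,3-diketone. Pinnick oxidation of 11 (NaClO2, NaH2PO4, 2-methylbut-2-ene, t-BuOH/H2O) would give 2,5-bis(benzyloxy)-3,4-dimethoxybenzoic acid F6.
- Esterification of phenol 13 with F6 (carbodiimide EDC, DMAP, CH2Cl2) would give 2-acetyl-3-(benzyloxy)-5-methoxyphenyl 2,5-bis(benzyloxy)-3,4-dimethoxybenzoate F7.
- Baker–Venkataraman rearrangement of F7 (KOH, pyridine, 50 °C) would give 1-[2-(benzyloxy)-6-hydroxy-4-methoxyphenyl]-3-[2,5-bis(benzyloxy)-3,4-dimethoxyphenyl]propane-1,3-dione F8.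
- Cyclodehydration of F8 with catalytic p-toluenesulfonic acid in toluene at 80 °C rejoins the route at 16, without any oxidant or iodine.

Step 9.
- Most likely failures: slow cleavage of the hindered 2'-benzyl ether with concurrent saturation of the C2=C3 bond of the pyranone, and air oxidation of the liberated hydroquinone during filtration.
- Fallback: setting out from 16, the benzyl ethers would be removed without a reductant by Lewis-acid dealkylation (BCl3, pentamethylbenzene as benzyl cation scavenger, CH2Cl2, −78 °C). This leads directly to 17 and passes through no new compound.

## Further compounds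

F1 | step 4 | 4-(3,3-diethoxyprop-1-en-2-yl)-2,3-dimethoxy-4-[(triethylsilyl)oxy]cyclobut-2-en-1-one (racemic) | CCOC(OCC)C(=C)C1(O[Si](CC)(CC)CC)C(OC)=C(OC)C1=O
F2 | step 4 | 5-(diethoxymethyl)-2,3-dimethoxy-4-[(triethylsilyl)oxy]phenol | CCOC(OCC)c1cc(O)c(OC)c(OC)c1O[Si](CC)(CC)CC
F3 | step 3 | (3,3-diethoxyprop-1-yn-1-yl)lithium | [Li]C#CC(OCC)OCC
F4 | step 3 | 4-(3,3-diethoxyprop-1-yn-1-yl)-4-hydroxy-2,3-dimethoxycyclobut-2-en-1-one (racemic) | CCOC(OCC)C#CC1(O)C(OC)=C(OC)C1=O
F5 | step 3 | 2-(diethoxymethyl)-5,6-dimethoxycyclohexa-2,5-diene-1,4-dione | CCOC(OCC)C1=CC(=O)C(OC)=C(OC)C1=O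
F6 | step 8 | 2,5-bis(benzyloxy)-3,4-dimethoxybenzoic acid | OC(=O)c1cc(OCc2ccccc2)c(OC)c(OC)c1OCc3ccccc3
F7 | step 8 | 2-acetyl-3-(benzyloxy)-5-methoxyphenyl 2,5-bis(benzyloxy)-3,4-dimethoxybenzoate | COc1cc(OC(=O)c2cc(OCc3ccccc3)c(OC)c(OC)c2OCc4ccccc4)c(C(C)=O)c(OCc5ccccc5)c1
F8 | step 8 | 1-[2-(benzyloxy)-6-hydroxy-4-methoxyphenyl]-3-[2,5-bis(benzyloxy)-3,4-dimethoxyphenyl]propane-1,3-dione | COc1cc(O)c(C(=O)CC(=O)c2cc(OCc3ccccc3)c(OC)c(OC)c2OCc4ccccc4)c(OCc5ccccc5)c1
F0 | step 9 | none | none
A1 | alternative 1 | methyl 9-[2,5-bis(benzyloxy)-3,4-dimethoxyphenyl]-3,5,7,9-tetraoxononanoate | COC(=O)CC(=O)CC(=O)CC(=O)CC(=O)c1cc(OCc2ccccc2)c(OC)c(OC)c1OCc3ccccc3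
A2 | alternative 1 | 2-[2,5-bis(benzyloxy)-3,4-dimethoxyphenyl]-5,7-dihydroxy-4H-chromen-4-one | Oc1cc(O)c2c(=O)cc(-c3cc(OCc4ccccc4)c(OC)c(OC)c3OCc5ccccc5)oc2c1
A3 | alternative 2 | (2Z)-3-[2,5-bis(benzyloxy)-3,4-dimethoxyphenyl]-3-(3,5-dimethoxyphenoxy)prop-2-enoic acid | OC(=O)/C=C(\Oc1cc(OC)cc(OC)c1)c2cc(OCc3ccccc3)c(OC)c(OC)c2OCc4ccccc4
A4 | alternative 2 | 2-[2,5-bis(benzyloxy)-3,4-dimethoxyphenyl]-5,7-dimethoxy-4H-chromen-4-one | COc1cc(OC)c2c(=O)cc(-c3cc(OCc4ccccc4)c(OC)c(OC)c3OCc5ccccc5)oc2c1
A5 | alternative 3 | 2-diazo-1-{6-[2,5-bis(benzyloxy)-3,4-dimethoxyphenyl]-4-oxo-4H-pyran-2-yl}ethan-1-one | [N-]=[N+]=CC(=O)c1cc(=O)cc(-c2cc(OCc3ccccc3)c(OC)c(OC)c2OCc4ccccc4)o1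
A6 | alternative 3 | methoxyethyne | COC#C
A7 | alternative 3 | 2-[2,5-bis(benzyloxy)-3,4-dimethoxyphenyl]-5-hydroxy-7-methoxy-4H-chromen-4-one | COc1cc(O)c2c(=O)cc(-c3cc(OCc4ccccc4)c(OC)c(OC)c3OCc5ccccc5)oc2c1
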